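**Strategy.** The lower pyran ring (ring F) is disconnected at O1–C2 and C3–C4. Its unsubstituted C4 methylene and its cis C2-aryl/C3-oxygen pair map onto an ortho-quinone methide of the lower phloroglucinol ring (ring D) with a bare methide carbon and onto a (Z)-styrylboronate. One oxa-[4+2] cycloaddition therefore closes ring F, makes both bonds and sets C2 and C3, with boron standing in for the C3 oxygen. Its precursor is octa-O-benzyl-EGCG carrying at C4, trans to the gallate, a 4,6-dibenzyloxy-2-hydroxy-3-(hydroxymethyl)phenyl group, so the upper unit and the 4→8 bond exist before ring F does.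

Key step: step 8

**Assumptions and remarks**
- Ring letters: upper unit A (phloroglucinol ring), C (pyran), B (pyrogallol ring); lower unit D, F, E in the same order. Atom numbers are flavan numbers; 4β means trans to the C3 oxygen. EGC = epigallocatechin, EGCG = its 3-O-gallate.
- (−)-Epigallocatechin, 3,5-bis(benzyloxy)phenol, 3,4,5-tris(benzyloxy)benzoyl chloride and 3,4,5-tris(benzyloxy)benzaldehyde are taken as catalogue compounds.
- The upper unit is built from (−)-epigallocatechin and the gallate is attached after C4 activation, because phenol benzylation and DDQ oxidation are best established on the free flavan-3-ol.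
- Which antipode of the phosphoric acid in step 8 matches the chiral upper unit cannot be predicted; the acid used is the one that gives the configuration drawn.
- The ring D phenol offers the C4 cation a para carbon as well as two equivalent ortho carbons; this is dealt with in step 4.

**Route**

Step 1
Reactants: 1 (−)-epigallocatechin (EGC)
Product: 2 5,7,3',4',5'-penta-O-benzyl-EGC (2R,3R, 2,3-cis, C3 hydroxyl free)
Conditions: BnBr (5.5 equiv), K2CO3 (6 equiv), DMF, −10 °C to rt, argon
Reagents that add atoms: benzyl bromide, BrCc1ccccc1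
Why: Fivefold Williamson etherification with a weak carbonate base alkylates only the phenols, since the C3 alcohol is not deprotonated, and run cold under argon it should cap them before phenoxide-driven opening of ring C can epimerise C2.

Step 2
Reactants: 2 penta-O-benzyl-EGC
Product: 3 4β-(2-ethoxyethoxy)-penta-O-benzyl-EGC (C4 ether trans to the C3 hydroxyl)
Conditions: DDQ (2 equiv), 2-ethoxyethanol (5 equiv), CH2Cl2, rt
Reagents that add atoms: 2-ethoxyethanol, CCOCCO
Why: DDQ benzylic oxidation with alcohol trapping, established for O-benzylated flavan-3-ols, should abstract hydride from C4 (activated by the ortho and para oxygens of ring A) and let the alcohol add opposite the C2 aryl and C3 hydroxyl groups; the C4 configuration is ionised again in step 4.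

Step 3
Reactants: 3 4β-(2-ethoxyethoxy)-penta-O-benzyl-EGC; 4 3,4,5-tris(benzyloxy)benzoyl chloride
Product: 5 4β-(2-ethoxyethoxy)-octa-O-benzyl-EGCG (C4 ether trans to the C3 ester oxygen)
Conditions: 4 (1.5 equiv), Et3N, DMAP (0.2 equiv), CH2Cl2, 0 °C to rt
Reagents that add atoms: none
Why: DMAP-catalysed acylation of the secondary C3 alcohol through the acylpyridinium ion is a base-buffered esterification that breaks no bond to a stereocentre and leaves the acid-labile C4 ether in place.

Step 4
Reactants: 5 4β-(2-ethoxyethoxy)-octa-O-benzyl-EGCG; 6 3,5-bis(benzyloxy)phenol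
Product: 7 4β-[2,4-bis(benzyloxy)-6-hydroxyphenyl]-octa-O-benzyl-EGCG (C4 aryl trans to the C3 ester oxygen)
Conditions: 6 (4 equiv), TMSOTf (0.2 equiv), CH2Cl2, −78 to −40 °C; Et3N quench
Reagents that add atoms: none
Why: Friedel–Crafts alkylation in which the C3 gallate carbonyl bridges the C4 cation on the face it shares with the C2 aryl group, so the phenol should attack from the other face (4β), at an ortho carbon in preference to the para carbon that lies between two benzyloxy groups (the situation that disfavours C6 of flavans in interflavan couplings), while excess phenol suppresses self-condensation.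

Step 5
Reactants: 7 4β-[2,4-bis(benzyloxy)-6-hydroxyphenyl]-octa-O-benzyl-EGCG
Product: 9 4β-[4,6-bis(benzyloxy)-2-hydroxy-3-(hydroxymethyl)phenyl]-octa-O-benzyl-EGCG, via cyclic phenylboronate 8 (not isolated)
Conditions: PhB(OH)2 (1.5 equiv), (CH2O)n, EtCO2H (cat.), toluene, 85 °C, 4 Å MS; then propane-1,3-diol, THF, rt; Et3N-deactivated silica
Reagents that add atoms: formaldehyde (as paraformaldehyde), C=O
Why: Boronic-acid-templated ortho-hydroxymethylation of a phenol, in which the phenylboronate ester formed at the ring D hydroxyl delivers formaldehyde through a six-membered transition state to the only free ortho carbon (the future C4a), and diol exchange then frees the salicyl alcohol with no acid stronger than catalytic propionic acid present.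

Step 6
Reactants: 10 3,4,5-tris(benzyloxy)benzaldehyde
Product: 11 1,2,3-tris(benzyloxy)-5-ethynylbenzene
Conditions: dimethyl (1-diazo-2-oxopropyl)phosphonate, K2CO3, MeOH/THF, rt
Reagents that add atoms: dimethyl (1-diazo-2-oxopropyl)phosphonate, COP(=O)(OC)C(=[N+]=[N-])C(C)=O
Why: Ohira–Bestmann (Seyferth–Gilbert) homologation, in which the diazomethylphosphonate anion olefinates the non-enolisable aldehyde and the diazoalkene loses nitrogen with a 1,2-hydrogen shift to give the terminal alkyne under conditions that spare benzyl ethers.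

Step 7
Reactants: 11 1,2,3-tris(benzyloxy)-5-ethynylbenzene
Product: 12 (Z)-2-(3,4,5-tris(benzyloxy)phenyl)ethenyl pinacolboronate
Conditions: HBpin, [Rh(cod)Cl]2 (1.5 mol %), P(i-Pr)3 (6 mol %), Et3N, cyclohexane, rt
Reagents that add atoms: pinacolborane, [H]B1OC(C)(C)C(C)(C)O1
Why: Rhodium-catalysed trans-hydroboration of a terminal alkyne, which runs through a rhodium vinylidene so that boron and hydrogen end up anti across the alkene and the Z alkenylboronate should result instead of the E isomer of ordinary syn-hydroboration.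

Step 8
Reactants: 9 4β-[4,6-bis(benzyloxy)-2-hydroxy-3-(hydroxymethyl)phenyl]-octa-O-benzyl-EGCG; 12 (Z)-2-(3,4,5-tris(benzyloxy)phenyl)ethenyl pinacolboronate
Product: 14 trideca-O-benzyl 4β→8 dimer bearing pinacolboryl at lower C3 (lower C2 aryl cis to boron; upper gallate in place), via ring D ortho-quinone methide 13 (not isolated)
Conditions: 3,3'-bis(2,4,6-triisopropylphenyl)-1,1'-binaphthyl-2,2'-diyl hydrogen phosphate (10 mol %, whichever enantiomer leads to 14), 12 (3 equiv), 5 Å MS, toluene, 40 °C, 9 added slowly by syringe pump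
Reagents that add atoms: none
Why: Proposed new method: the phosphoric acid should ionise the benzylic C–OH bond of 9, which is flanked by ortho and para benzyloxy groups and an ortho hydroxyl, and release ortho-quinone methide 13 as a hydrogen-bonded complex whose exocyclic CH2 (future C4) bonds to the boron-bearing alkene carbon of 12 (future C3) while the ring D oxygen (future O1) bonds to the aryl-bearing carbon (future C2) in an asynchronous inverse-electron-demand oxa-[4+2] cycloaddition. The closest known reaction type is the Brønsted-acid-catalysed [4+2] cycloaddition of ortho-quinone methides, generated from ortho-hydroxybenzyl alcohols, with styrenes to give 2-arylchromans; an alkenylboronate has not served as the two-carbon partner, and the regiochemistry is expected because the electron-rich aryl group stabilises positive charge at the future C2. Ring F is closed by this intermolecular [4+2] addition, suprafacial on the alkene, with O1–C2 and C3–C4 formed in one event and no endo/exo question because the methide carbon carries two hydrogens. The cis relationship of C2 and C3 is dictated by the Z geometry of 12, provided ring closure outruns rotation about C2–C3, and their absolute configuration (that of 14, leading to the EGCG-type lower unit) is decided by which alkene face meets the methide, under control of the chiral phosphate held at the methide oxygen together with the upper flavan unit on C8 next to that oxygen. The step needs face selectivity and chemoselectivity for the alkene over the free arene carbons (C6 and C8 of ring A, C6 of ring D) that could also trap the methide; slow addition of 9 into excess 12 keeps the methide dilute, and the two possible cycloadducts are diastereomers that should separate by chromatography. The weakly acidic medium, kept dry by the sieves, should leave the 4→8 bond, the gallate ester and the pinacolboronate intact.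

Step 9
Reactants: 14 trideca-O-benzyl 4β→8 dimer bearing pinacolboryl at lower C3
Product: 16 trideca-O-benzyl EGCG-(4β→8)-EGC (lower C3 hydroxyl free; 2,3-cis), via borate ester 15 (not isolated)
Conditions: NaBO3·4H2O (5 equiv), THF/H2O (1:1), rt
Reagents that add atoms: sodium perborate (NaBO3·4H2O), [Na+].[O-]OB=O
Why: Perborate oxidation of a secondary alkyl pinacolboronate, in which C3 migrates from boron to oxygen with retention so the C3–O bond stays cis to the C2 aryl group, in a medium mild enough to spare the gallate ester and to avoid β-elimination of the boronate toward O1.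

Step 10
Reactants: 16 trideca-O-benzyl EGCG-(4β→8)-EGC; 4 3,4,5-tris(benzyloxy)benzoyl chloride
Product: 17 hexadeca-O-benzyl-rhodisin
Conditions: 4 (3 equiv), Et3N, DMAP (cat.), CH2Cl2, rt to 40 °C
Reagents that add atoms: none
Why: DMAP-catalysed acylation of the hindered axial secondary alcohol through the acylpyridinium ion forms the ester without breaking the C3–O bond, so the stereocentre is untouched.

Step 11
Reactants: 17 hexadeca-O-benzyl-rhodisin
Product: 18 rhodisin
Conditions: H2 (1 atm), Pd(OH)2/C, THF/MeOH/H2O, rt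
Reagents that add atoms: none
Why: Neutral hydrogenolysis of the sixteen benzyl ethers cleaves only O–CH2Ph bonds, so both gallate esters, the 4→8 bond and all five stereocentres should be retained.

**Compound list**

1 | (−)-epigallocatechin (EGC), 2R,3R, 2,3-cis | O[C@@H]1Cc2c(O)cc(O)cc2O[C@@H]1c1cc(O)c(O)c(O)c1 | starting material

2 | 5,7,3',4',5'-penta-O-benzyl-EGC, (2R,3R)-5,7-bis(benzyloxy)-2-[3,4,5-tris(benzyloxy)phenyl]chroman-3-ol | O[C@@H]1Cc2c(OCc9ccccc9)cc(OCc9ccccc9)cc2O[C@@H]1c1cc(OCc9ccccc9)c(OCc9ccccc9)c(OCc9ccccc9)c1 | intermediate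

3 | 4β-(2-ethoxyethoxy)-penta-O-benzyl-EGC (C2, C3 as in EGC; C4 ether trans to the C3 hydroxyl) | O[C@@H]1[C@@H](OCCOCC)c2c(OCc9ccccc9)cc(OCc9ccccc9)cc2O[C@@H]1c1cc(OCc9ccccc9)c(OCc9ccccc9)c(OCc9ccccc9)c1 | intermediate

4 | 3,4,5-tris(benzyloxy)benzoyl chloride | O=C(Cl)c1cc(OCc2ccccc2)c(OCc2ccccc2)c(OCc2ccccc2)c1 | starting material

5 | 4β-(2-ethoxyethoxy)-octa-O-benzyl-EGCG (C2, C3 as in EGCG; C4 ether trans to the C3 ester oxygen) | O=C(O[C@@H]1[C@@H](OCCOCC)c2c(OCc9ccccc9)cc(OCc9ccccc9)cc2O[C@@H]1c1cc(OCc9ccccc9)c(OCc9ccccc9)c(OCc9ccccc9)c1)c1cc(OCc9ccccc9)c(OCc9ccccc9)c(OCc9ccccc9)c1 | intermediate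

6 | 3,5-bis(benzyloxy)phenol | Oc1cc(OCc2ccccc2)cc(OCc2ccccc2)c1 | starting material

7 | 4β-[2,4-bis(benzyloxy)-6-hydroxyphenyl]-octa-O-benzyl-EGCG (C4 aryl trans to the C3 ester oxygen) | O=C(O[C@@H]1[C@@H](c2c(O)cc(OCc9ccccc9)cc2OCc9ccccc9)c2c(OCc9ccccc9)cc(OCc9ccccc9)cc2O[C@@H]1c1cc(OCc9ccccc9)c(OCc9ccccc9)c(OCc9ccccc9)c1)c1cc(OCc9ccccc9)c(OCc9ccccc9)c(OCc9ccccc9)c1 | intermediate

8 | cyclic phenylboronate of 9: 5,7-bis(benzyloxy)-2-phenyl-4H-1,3,2-benzodioxaborinin-8-yl group on C4β of octa-O-benzyl-EGCG | O=C(O[C@@H]1[C@@H](c2c3OB(c4ccccc4)OCc3c(OCc9ccccc9)cc2OCc9ccccc9)c2c(OCc9ccccc9)cc(OCc9ccccc9)cc2O[C@@H]1c1cc(OCc9ccccc9)c(OCc9ccccc9)c(OCc9ccccc9)c1)c1cc(OCc9ccccc9)c(OCc9ccccc9)c(OCc9ccccc9)c1 | intermediate (not isolated)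

9 | 4β-[4,6-bis(benzyloxy)-2-hydroxy-3-(hydroxymethyl)phenyl]-octa-O-benzyl-EGCG (cycloaddition precursor) | O=C(O[C@@H]1[C@@H](c2c(O)c(CO)c(OCc9ccccc9)cc2OCc9ccccc9)c2c(OCc9ccccc9)cc(OCc9ccccc9)cc2O[C@@H]1c1cc(OCc9ccccc9)c(OCc9ccccc9)c(OCc9ccccc9)c1)c1cc(OCc9ccccc9)c(OCc9ccccc9)c(OCc9ccccc9)c1 | intermediate

10 | 3,4,5-tris(benzyloxy)benzaldehyde | O=Cc1cc(OCc2ccccc2)c(OCc2ccccc2)c(OCc2ccccc2)c1 | starting material

11 | 1,2,3-tris(benzyloxy)-5-ethynylbenzene | C#Cc1cc(OCc2ccccc2)c(OCc2ccccc2)c(OCc2ccccc2)c1 | intermediate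

12 | (Z)-4,4,5,5-tetramethyl-2-[2-(3,4,5-tris(benzyloxy)phenyl)ethenyl]-1,3,2-dioxaborolane | CC1(C)OB(/C=C\c2cc(OCc3ccccc3)c(OCc3ccccc3)c(OCc3ccccc3)c2)OC1(C)C | intermediate

13 | ring D ortho-quinone methide (C8a=O, exocyclic C4a=CH2, 5,7-bis(benzyloxy)) on C4β of octa-O-benzyl-EGCG | O=C(O[C@@H]1[C@@H](C2=C(OCc9ccccc9)C=C(OCc9ccccc9)C(=C)C2=O)c2c(OCc9ccccc9)cc(OCc9ccccc9)cc2O[C@@H]1c1cc(OCc9ccccc9)c(OCc9ccccc9)c(OCc9ccccc9)c1)c1cc(OCc9ccccc9)c(OCc9ccccc9)c(OCc9ccccc9)c1 | intermediate (not isolated)

14 | trideca-O-benzyl dimer: octa-O-benzyl-EGCG unit linked 4β→8 to a 5,7,3',4',5'-penta-O-benzyl-flavan bearing pinacolboryl at C3, cis to the C2 aryl group, spatial arrangement at lower C2 and C3 as in EGCG | O=C(O[C@@H]1[C@@H](c2c(OCc9ccccc9)cc(OCc9ccccc9)c3c2O[C@H](c2cc(OCc9ccccc9)c(OCc9ccccc9)c(OCc9ccccc9)c2)[C@H](B2OC(C)(C)C(C)(C)O2)C3)c2c(OCc9ccccc9)cc(OCc9ccccc9)cc2O[C@@H]1c1cc(OCc9ccccc9)c(OCc9ccccc9)c(OCc9ccccc9)c1)c1cc(OCc9ccccc9)c(OCc9ccccc9)c(OCc9ccccc9)c1 | intermediate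

15 | borate ester of 16 (lower C3–O–Bpin, configuration retained) | O=C(O[C@@H]1[C@@H](c2c(OCc9ccccc9)cc(OCc9ccccc9)c3c2O[C@H](c2cc(OCc9ccccc9)c(OCc9ccccc9)c(OCc9ccccc9)c2)[C@H](OB2OC(C)(C)C(C)(C)O2)C3)c2c(OCc9ccccc9)cc(OCc9ccccc9)cc2O[C@@H]1c1cc(OCc9ccccc9)c(OCc9ccccc9)c(OCc9ccccc9)c1)c1cc(OCc9ccccc9)c(OCc9ccccc9)c(OCc9ccccc9)c1 | intermediate (not isolated)

16 | trideca-O-benzyl EGCG-(4β→8)-EGC, lower unit 2R,3R with free C3 hydroxyl | O=C(O[C@@H]1[C@@H](c2c(OCc9ccccc9)cc(OCc9ccccc9)c3c2O[C@H](c2cc(OCc9ccccc9)c(OCc9ccccc9)c(OCc9ccccc9)c2)[C@H](O)C3)c2c(OCc9ccccc9)cc(OCc9ccccc9)cc2O[C@@H]1c1cc(OCc9ccccc9)c(OCc9ccccc9)c(OCc9ccccc9)c1)c1cc(OCc9ccccc9)c(OCc9ccccc9)c(OCc9ccccc9)c1 | intermediate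

17 | hexadeca-O-benzyl-rhodisin, perbenzylated EGCG-(4β→8)-EGCG | O=C(O[C@@H]1[C@@H](c2c(OCc9ccccc9)cc(OCc9ccccc9)c3c2O[C@H](c2cc(OCc9ccccc9)c(OCc9ccccc9)c(OCc9ccccc9)c2)[C@H](OC(=O)c2cc(OCc9ccccc9)c(OCc9ccccc9)c(OCc9ccccc9)c2)C3)c2c(OCc9ccccc9)cc(OCc9ccccc9)cc2O[C@@H]1c1cc(OCc9ccccc9)c(OCc9ccccc9)c(OCc9ccccc9)c1)c1cc(OCc9ccccc9)c(OCc9ccccc9)c(OCc9ccccc9)c1 | intermediate

18 | rhodisin, EGCG-(4β→8)-EGCG | O=C(O[C@@H]1[C@@H](c2c(O)cc(O)c3c2O[C@H](c2cc(O)c(O)c(O)c2)[C@H](OC(=O)c2cc(O)c(O)c(O)c2)C3)c2c(O)cc(O)cc2O[C@@H]1c1cc(O)c(O)c(O)c1)c1cc(O)c(O)c(O)c1 | target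

**Step count**

Total step count: 11. Longest linear sequence: 9 steps (steps 1–5 and 8–11, from EGC); the boronate branch (steps 6 and 7) joins at step 8.

**Steps most likely to fail**

1. Step 8 (Proposed new method). Three processes threaten it. The stabilised methide may be trapped by free arene carbons of a second molecule faster than by the weakly nucleophilic alkenylboronate, which leads to oligomerisation. Face selection on the alkene may be poor. A stepwise path could allow rotation about C2–C3 and lose the cis relationship. The fallback replaces the cycloaddition by the established Lewis-acid interflavan coupling of two benzylated flavan units. It sets out from compound 2, which DMAP-catalysed acylation with compound 4 (Et3N, CH2Cl2, rt) should convert into octa-O-benzyl-EGCG F1. With F1 in excess and catalytic TMSOTf in CH2Cl2 at −78 °C, C8 of ring A of F1 should attack the C4 cation released from compound 5, trans to the participating gallate. This should give compound 17 directly, where the route is rejoined before step 11.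

2. Step 5. Ester formation with phenylboronic acid may be slow at the hindered ring D hydroxyl. In the warm, weakly acidic medium the electron-rich benzylic C–O bond may also ionise too early, so that the product condenses with itself. The fallback sets out from compound 7 and replaces the templated hydroxymethylation by formylation and reduction. Magnesium-mediated ortho-formylation (Casnati–Skattebøl; MgCl2, Et3N, paraformaldehyde, THF, reflux) should give 4β-[4,6-bis(benzyloxy)-3-formyl-2-hydroxyphenyl]-octa-O-benzyl-EGCG F2 under basic conditions. NaBH4 in THF/MeOH at 0 °C should then reduce the aldehyde and leave the gallate ester, returning to the route at compound 9.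

3. Step 4. The acid promoter may re-ionise the newly formed C4–aryl bond. The adduct could then drift toward alkylation at the para carbon or toward alkylation of a second flavan molecule, which erodes regiocontrol and gives oligomers. The fallback sets out from compound 5 and changes the mode of activation to a thioether donor. Phenylmethanethiol with catalytic TMSOTf in CH2Cl2 at −78 °C should give 4β-(benzylsulfanyl)-octa-O-benzyl-EGCG F3. Thiophilic activation of F3 with AgBF4 in THF at 0 °C, with excess compound 6 and 2,6-di-tert-butyl-4-methylpyridine as proton scavenger, should then form the C4–aryl bond under kinetic, non-acidic conditions and return to the route at compound 7.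

**Further compounds**

F1 | step 8 | octa-O-benzyl-EGCG, (2R,3R)-5,7-bis(benzyloxy)-2-[3,4,5-tris(benzyloxy)phenyl]chroman-3-yl 3,4,5-tris(benzyloxy)benzoate | O=C(O[C@@H]1Cc2c(OCc9ccccc9)cc(OCc9ccccc9)cc2O[C@@H]1c1cc(OCc9ccccc9)c(OCc9ccccc9)c(OCc9ccccc9)c1)c1cc(OCc9ccccc9)c(OCc9ccccc9)c(OCc9ccccc9)c1
F2 | step 5 | 4β-[4,6-bis(benzyloxy)-3-formyl-2-hydroxyphenyl]-octa-O-benzyl-EGCG | O=C(O[C@@H]1[C@@H](c2c(O)c(C=O)c(OCc9ccccc9)cc2OCc9ccccc9)c2c(OCc9ccccc9)cc(OCc9ccccc9)cc2O[C@@H]1c1cc(OCc9ccccc9)c(OCc9ccccc9)c(OCc9ccccc9)c1)c1cc(OCc9ccccc9)c(OCc9ccccc9)c(OCc9ccccc9)c1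
F3 | step 4 | 4β-(benzylsulfanyl)-octa-O-benzyl-EGCG | O=C(O[C@@H]1[C@@H](SCc9ccccc9)c2c(OCc9ccccc9)cc(OCc9ccccc9)cc2O[C@@H]1c1cc(OCc9ccccc9)c(OCc9ccccc9)c(OCc9ccccc9)c1)c1cc(OCc9ccccc9)c(OCc9ccccc9)c(OCc9ccccc9)c1
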